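**Route overview**

- Enabling feature (double primes mark the flavone unit, single primes ring B): the C3–C3'' bond joins the ketone alpha-carbons of two C15 units, so C4–C3–C3''–C4'' is a 1,4-diketone. The flavone unit is the flavanone unit less two hydrogens across C2''=C3'', so the target is the mono-dehydro form of a C2-symmetric 3,3''-binaringenin.
- Cuts, in retrosynthetic order: the six O–benzyl bonds; the C2''=C3'' double bond (back to a second flavanone); the C3–C3'' bond, giving two identical (2S)-flavanone enol silanes; then in each unit the C2–C1' aryl bond (chromone plus arylboronic acid) and the O1–C2 and C2–C3 bonds of ring C (acetophenone plus a one-carbon formamide acetal).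
- Forward order: ring C (the 4-pyranone) is closed on the phloroglucinol ring A, ring B is added at C2, two complete flavanones are joined C3 to C3'' by one-electron oxidation of their enol silane, one dihydropyranone is dehydrogenated to the flavone, and the benzyl groups come off last.
- Stereochemistry: C2 (S) comes from the chiral ligand of the catalytic conjugate addition. C3 (R) comes from C–C bond formation anti to the C2 aryl group, which is also the thermodynamic 2,3-trans position. The two stereocentres of the second unit are erased on purpose by the dehydrogenation.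

Key step: step 5

Assumption: the (R)-antipode of the pyridine-oxazoline ligand is taken to deliver the 2S flavanone, by analogy with the facial sense known for cyclic enones; the configuration of 7 is to be checked (chiral HPLC, or hydrogenolysis of a sample to naringenin) and the (S)-ligand used instead if the sense proves opposite.

**Step 1**
Reactants: 1 2',4',6'-trihydroxyacetophenone
Product: 2 4',6'-bis(benzyloxy)-2'-hydroxyacetophenone
Conditions: BnBr (2.1 equiv), K2CO3 (2.2 equiv), DMF, 0 °C to rt
Reagents that add atoms: benzyl bromide, BrCc1ccccc1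
Why: Williamson ether synthesis in which the 4'-OH and one ortho OH are alkylated, while the remaining ortho OH, held in a hydrogen bond to the acetyl carbonyl and therefore the least nucleophilic, should stay free when the bromide is limited to two equivalents.

**Step 2**
Reactants: 2 4',6'-bis(benzyloxy)-2'-hydroxyacetophenone; 3 N,N-dimethylformamide dimethyl acetal
Product: 5 5,7-bis(benzyloxy)-4H-chromen-4-one, via enaminone 4 (not isolated)
Conditions: 3 (3 equiv), toluene, 95 °C; evaporate; then conc. HCl, CH2Cl2, 40 °C
Reagents that add atoms: none
Why: Condensation of the acetyl methyl group with the formamide acetal gives the vinylogous amide 4, and under acid the free 2'-OH adds to its beta-carbon with expulsion of dimethylamine (addition–elimination, the enaminone route to chromones), which closes ring C with C2 supplied by 3.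

**Step 3**
Reactants: 5 5,7-bis(benzyloxy)-4H-chromen-4-one; 6 4-(benzyloxy)phenylboronic acid
Product: 7 (2S)-5,7-bis(benzyloxy)-2-[4-(benzyloxy)phenyl]chroman-4-one
Conditions: 6 (2.5 equiv), Pd(OCOCF3)2 (10 mol%), (R)-4-tert-butyl-2-(pyridin-2-yl)-4,5-dihydrooxazole (12 mol%), NH4PF6 (30 mol%), H2O (5 equiv), ClCH2CH2Cl, 60 °C
Reagents that add atoms: none
Why: Catalytic asymmetric conjugate addition of an arylboronic acid to a chromone (Hayashi–Miyaura-type 1,4-addition with a cationic divalent palladium pyridine-oxazoline catalyst): aryl transfer from boron to palladium, enantioface-selective insertion of C2=C3 into the aryl–palladium bond and protonolysis of the palladium enolate by water set C2 under ligand control, and the non-basic medium should spare the flavanone from retro-oxa-Michael opening.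

**Step 4**
Reactants: 7 (2S)-5,7-bis(benzyloxy)-2-[4-(benzyloxy)phenyl]chroman-4-one
Product: 8 trimethyl{[(2S)-5,7-bis(benzyloxy)-2-(4-benzyloxyphenyl)-2H-chromen-4-yl]oxy}silane
Conditions: Me3SiOSO2CF3 (1.3 equiv), Et3N (2.5 equiv), CH2Cl2, −20 to 0 °C; pentane, filtration, used at once
Reagents that add atoms: trimethylsilyl trifluoromethanesulfonate, C[Si](C)(C)OS(=O)(=O)C(F)(F)F
Why: Soft enolisation (silyl triflate on the carbonyl oxygen, then removal of a C3 proton by the amine) gives the only possible enol silane without a free enolate ever being present, so E1cB opening to the chalcone and loss of the C2 configuration should not occur.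

**Step 5**
Reactants: 8 trimethyl{[(2S)-5,7-bis(benzyloxy)-2-(4-benzyloxyphenyl)-2H-chromen-4-yl]oxy}silane (two molecules)
Product: 9 (2S,3R,2''S,3''R)-hexa-O-benzyl-3,3''-binaringenin (two (2S,3R)-5,7-bis(benzyloxy)-2-[4-(benzyloxy)phenyl]chroman-4-one units joined C3 to C3'')
Conditions: (NH4)2Ce(NO3)6 (1.1 equiv per 8, added slowly), NaHCO3 (2.5 equiv), MeCN/CH2Cl2, −20 °C, concentrated solution; chromatography, then crystallisation to remove any dimer containing an (R)-unit
Reagents that add atoms: none
Why: Tetravalent cerium removes one electron from the electron-rich enol silane 8; the radical cation sheds its silyl group and becomes a C3-centred alpha-keto radical, which is captured at C3 by a second molecule of 8 (or by a second radical), and a further one-electron oxidation with loss of the second silyl group unveils the 1,4-diketone, trivalent cerium being the spent oxidant. The closest known reaction type is the (NH4)2Ce(NO3)6-mediated oxidative homocoupling of trimethylsilyl enol ethers of aryl and cyclic aryl ketones to 1,4-diketones. No ring is closed: two intact chromanone rings are joined by an intermolecular C3–C3'' bond. Both new stereocentres (C3 and C3'') are controlled by the neighbouring C2 aryl group, which blocks one face of the planar C3 radical and of the enol ether, so each end of the bond forms anti to it and the 2,3-trans, 2'',3''-trans (3R,3''R) dimer results; this is also the thermodynamic arrangement, reachable by mild acid equilibration. The step needs C–C coupling at C3 rather than C–O coupling, nitrate capture or loss of the C2 hydrogen: C3 is the only enolisable position, the partners are identical so no cross-selectivity arises, the spin of the aryl-conjugated alpha-keto radical resides on carbon, and a high concentration of 8 with slow addition of the oxidant favours the bimolecular C–C event. The medium is oxidative and buffered, so the free enolate that would open to the chalcone and racemise C2 is never present.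

**Step 6**
Reactants: 9 (2S,3R,2''S,3''R)-hexa-O-benzyl-3,3''-binaringenin
Product: 10 (2S,3R)-5,7-bis(benzyloxy)-2-[4-(benzyloxy)phenyl]-3-{5,7-bis(benzyloxy)-2-[4-(benzyloxy)phenyl]-4-oxo-4H-chromen-3-yl}chroman-4-one
Conditions: DDQ (1.1 equiv), 1,4-dioxane, 100 °C, stopped near half conversion; 9 recovered and resubmitted
Reagents that add atoms: none
Why: DDQ dehydrogenation of a flavanone to a flavone (hydride abstraction from the benzylic, oxygen-bearing C2'', then loss of the C3'' proton); because the two units of C2-symmetric 9 are equivalent, a limiting amount of oxidant should give a single mono-dehydro product beside recoverable 9 and the separable achiral bis-flavone, and the surviving C3 centre sits in its thermodynamic trans position (any cis epimer would be corrected with catalytic p-TsOH in CH2Cl2, never with strong base).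

**Step 7**
Reactants: 10 (2S,3R)-5,7-bis(benzyloxy)-2-[4-(benzyloxy)phenyl]-3-{5,7-bis(benzyloxy)-2-[4-(benzyloxy)phenyl]-4-oxo-4H-chromen-3-yl}chroman-4-one
Product: 11 (2S,3R)-5,7-dihydroxy-2-(4-hydroxyphenyl)-3-[5,7-dihydroxy-2-(4-hydroxyphenyl)-4-oxo-4H-chromen-3-yl]chroman-4-one (CNP0208264.1)
Conditions: H2 (1 atm), 10% Pd on carbon, THF/MeOH, rt, stopped after uptake of six equivalents
Reagents that add atoms: none
Why: Hydrogenolysis of six aryl benzyl ethers, which should be much faster than reduction of the tetrasubstituted, vinylogous-ester C2''=C3'' bond or of the two aryl ketones, and the neutral medium leaves C2 and C3 untouched.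

**Compound list**

1 | 2',4',6'-trihydroxyacetophenone | CC(=O)c1c(O)cc(O)cc1O | starting material
2 | 4',6'-bis(benzyloxy)-2'-hydroxyacetophenone | CC(=O)c1c(O)cc(OCc2ccccc2)cc1OCc1ccccc1 | intermediate
3 | N,N-dimethylformamide dimethyl acetal | COC(OC)N(C)C | starting material
4 | (E)-1-[2,4-bis(benzyloxy)-6-hydroxyphenyl]-3-(dimethylamino)prop-2-en-1-one (enaminone) | CN(C)/C=C/C(=O)c1c(O)cc(OCc2ccccc2)cc1OCc1ccccc1 | intermediate
5 | 5,7-bis(benzyloxy)-4H-chromen-4-one | O=c1ccoc2cc(OCc3ccccc3)cc(OCc3ccccc3)c12 | intermediate
6 | 4-(benzyloxy)phenylboronic acid | OB(O)c1ccc(OCc2ccccc2)cc1 | starting material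
7 | (2S)-5,7-bis(benzyloxy)-2-[4-(benzyloxy)phenyl]chroman-4-one | O=C1c2c(OCc3ccccc3)cc(OCc3ccccc3)cc2O[C@H](c2ccc(OCc3ccccc3)cc2)C1 | intermediate
8 | trimethyl{[(2S)-5,7-bis(benzyloxy)-2-(4-benzyloxyphenyl)-2H-chromen-4-yl]oxy}silane | C[Si](C)(C)OC1=C[C@@H](c2ccc(OCc3ccccc3)cc2)Oc2cc(OCc3ccccc3)cc(OCc3ccccc3)c21 | intermediate
9 | (2S,3R,2''S,3''R)-hexa-O-benzyl-3,3''-binaringenin | O=C1c2c(OCc3ccccc3)cc(OCc3ccccc3)cc2O[C@H](c2ccc(OCc3ccccc3)cc2)[C@H]1[C@H]1C(=O)c2c(OCc3ccccc3)cc(OCc3ccccc3)cc2O[C@@H]1c1ccc(OCc2ccccc2)cc1 | intermediate
10 | (2S,3R)-5,7-bis(benzyloxy)-2-[4-(benzyloxy)phenyl]-3-{5,7-bis(benzyloxy)-2-[4-(benzyloxy)phenyl]-4-oxo-4H-chromen-3-yl}chroman-4-one | O=C1c2c(OCc3ccccc3)cc(OCc3ccccc3)cc2O[C@H](c2ccc(OCc3ccccc3)cc2)[C@H]1c1c(-c2ccc(OCc3ccccc3)cc2)oc2cc(OCc3ccccc3)cc(OCc3ccccc3)c2c1=O | intermediate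
11 | (2S,3R)-5,7-dihydroxy-2-(4-hydroxyphenyl)-3-[5,7-dihydroxy-2-(4-hydroxyphenyl)-4-oxo-4H-chromen-3-yl]chroman-4-one | O=C1c2c(O)cc(O)cc2O[C@H](c2ccc(O)cc2)[C@H]1c1c(-c2ccc(O)cc2)oc2cc(O)cc(O)c2c1=O | target

**Step count and risks**

Total step count: 7. Longest linear sequence: 7 steps (1 to 11); compounds 3 and 6 are bought.

Steps most likely to fail:

1. Step 5. The process at risk is capture of the C3 radical by nitrate, or its further oxidation followed by loss of the C2 hydrogen, outrunning the bimolecular C–C bond formation, which the flanking C2 aryl groups slow down. The fallback makes the coupling intramolecular through a temporary silicon tether. It sets out from 7: soft enolisation with iPr2Si(OSO2CF3)2 (0.5 equiv) and Et3N in CH2Cl2 should give bis{[(2S)-5,7-bis(benzyloxy)-2-(4-benzyloxyphenyl)-2H-chromen-4-yl]oxy}diisopropylsilane F1. Oxidation of F1 with (NH4)2Ce(NO3)6 and NaHCO3 in MeCN at −10 °C should form the C3–C3'' bond within the tethered pair, and loss of the silicon bridge on work-up returns the route at 9.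

2. Step 6. The process at risk is loss of differentiation between the two units: the second dehydrogenation keeping pace with the first, or hydride abstraction at the crowded C2'' being too slow to compete with decomposition. The fallback separates the differentiating event from the oxidation. It sets out from 9: TBSOSO2CF3 (1 equiv) and Et3N should give the 4''-(tert-butyldimethylsilyloxy) mono-enol ether F2, in which one unit of 9 is unchanged and the other is a 2H-chromene with a C3''=C4'' double bond. F2 is separable on amine-deactivated silica from unreacted 9 and from the bis-enol ether, both of which are returned to 9. Saegusa–Ito oxidation of F2 with Pd(OAc)2 in MeCN (beta-hydride elimination of the C2'' hydrogen) should then give the flavone unit and rejoin the route at 10.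

3. Step 3. The process at risk is slow insertion of the electron-rich, peri-substituted chromone into the aryl–palladium bond, with protodeboronation of the boronic acid and erosion of enantioface selectivity. The fallback builds ring C by oxa-Michael closure instead and resolves. It sets out from 2: Claisen–Schmidt condensation with 4-(benzyloxy)benzaldehyde (KOH, EtOH) should give (E)-1-[2,4-bis(benzyloxy)-6-hydroxyphenyl]-3-[4-(benzyloxy)phenyl]prop-2-en-1-one F3. Cyclisation with NaOAc in refluxing EtOH gives racemic 5,7-bis(benzyloxy)-2-[4-(benzyloxy)phenyl]chroman-4-one F4. Preparative HPLC on a cellulose carbamate chiral phase delivers the (2S)-enantiomer, which is 7; the (2R)-enantiomer is racemised through the chalcone with base and recycled.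

**Further compounds**

F1 | step 5 | bis{[(2S)-5,7-bis(benzyloxy)-2-(4-benzyloxyphenyl)-2H-chromen-4-yl]oxy}diisopropylsilane | CC(C)[Si](C(C)C)(OC1=C[C@@H](c2ccc(OCc3ccccc3)cc2)Oc2cc(OCc3ccccc3)cc(OCc3ccccc3)c21)OC1=C[C@@H](c2ccc(OCc3ccccc3)cc2)Oc2cc(OCc3ccccc3)cc(OCc3ccccc3)c21
F2 | step 6 | 4''-(tert-butyldimethylsilyloxy) mono-enol ether of 9 (geometry at all three stereocentres unchanged; the C2'' descriptor becomes R by the priority rules) | O=C1c2c(OCc3ccccc3)cc(OCc3ccccc3)cc2O[C@H](c2ccc(OCc3ccccc3)cc2)[C@H]1C1=C(O[Si](C)(C)C(C)(C)C)c2c(OCc3ccccc3)cc(OCc3ccccc3)cc2O[C@@H]1c1ccc(OCc2ccccc2)cc1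
F3 | step 3 | (E)-1-[2,4-bis(benzyloxy)-6-hydroxyphenyl]-3-[4-(benzyloxy)phenyl]prop-2-en-1-one | O=C(/C=C/c1ccc(OCc2ccccc2)cc1)c1c(O)cc(OCc2ccccc2)cc1OCc1ccccc1
F4 | step 3 | racemic 5,7-bis(benzyloxy)-2-[4-(benzyloxy)phenyl]chroman-4-one | O=C1CC(c2ccc(OCc3ccccc3)cc2)Oc2cc(OCc3ccccc3)cc(OCc3ccccc3)c21
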